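The data stem from a simulated flask for substances that don't exist, and the scatter is random.

Read at 15 d, the flask with 0.40 M of starting material and 2.50 equiv of partner shows a tris adduct that either stands still or still creeps, and two chemists disagree on which.

| flask | starting material | partner | remark | time |
|---|---|---|---|---|
| amber | 0.20 M | 2.5 equiv | run made earlier |  |
| green | 0.30 M | 2.5 equiv | run made earlier |  |
| teal | 0.40 M | 3.8 equiv | run made earlier |  |
| flask | 0.40 M | 2.50 equiv |  | 15 d |

| run | time / d | tris adduct / % | double product / % |
|---|---|---|---|
| amber | 1.04 | 17 | 0 |
| amber | 1.67 | 15 | 3 |
| amber | 3.00 | 17 | 1 |
| amber | 6.00 | 19 | 0 |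
| amber | 12.0 | 17 | 0 |
| green | 2.50 | 23 | 0 |
| green | 5.00 | 18 | 0 |
| green | 8.00 | 23 | 0 |
| green | 10.0 | 24 | 1 |
| green | 12.0 | 22 | 0 |
| teal | 1.04 | 36 | 0 |
| teal | 1.67 | 38 | 3 |
| teal | 3.00 | 36 | 0 |
| teal | 6.00 | 36 | 1 |
| teal | 12.0 | 35 | 2 |

(standard deviation of a reading: 1.5 percentage points)

- the reaction counts as stopped when no species that holds the starting material changes by six tenths of a point or more over the second half of the time

1. why nothing more happens at 15 d, or that something still does (it is still moving / the partner has run out first / all of the starting material has reacted)
2. the tris adduct standing at 15 d, as a percentage of the starting material charged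

The first chemist sees a balance between tris adduct and reagents with a slow leak beyond it. The forecast is hers: 26%, and it is still moving, on the ground that “Neither reagent is exhausted, so the system is still slowly moving”.

The second chemist, whose reckoning I follow, sees a fork. In her view what is formed either meets more partner and goes on to the tris adduct, or is lost beside it, and the flat line is a finished reaction. Teal reads 36% at 1.04 d and 35% at 12.0 d, a difference of 1 percentage point against a scatter of 1.5 points.

Over its readings, amber averages 17.0% of the charge at a partner charge of 0.500 M. Green averages 22.0% at 0.750 M, with the same equivalents; teal has other equivalents, so it stays out. At these equivalents she writes the plateau as a ceiling times the partner charge, over the partner charge plus the even charge, the partner charge at which the two roads run level. The two pairs give an even charge of 1.07 M and a ceiling of 53.4%, both rough readings. At the flask's 1.00 M this gives 25.8%, with the reaction over. The number hardly parts them; the ending does.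

The flask gives 24.4%, and all of the starting material has reacted.

    starting material + partner → first product (k = 0.570 /M/h)
    partner + first product → double product (k = 0.190 /M/h)
    partner + double product → tris adduct (k = 0.820 /M/h)
    first product → side product (k = 0.110 /h)
    2 starting material → homo dimer (k = 2.30 /M/h)

At 15.0 d the starting material, the limiting reagent, stands at 0%, with 63% of the partner left. The first chemist's ending holds early in this flask: the side product is still rising, from 18.2% at 0.750 d to 18.6% at 3.00 d. With the even charge, the rule stood 1.4 points above this flask. In the neighbour flask with 0.10 M of starting material and the same equivalents, the partner charge of 0.250 M lies below the even charge. The rule gives 10.1% there, and that flask stands at 11.3%.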